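Readings and results were computed with constants of no real substance.

The trap with a racemate is to take the product ratio of an early reading for a property of the whole run.

| setting | alpha | eta | theta | east | south-east | north | west |
|---|---|---|---|---|---|---|---|
| left-handed substrate | 28 mM | 44 mM | 20 mM | 20 mM | 20 mM | 20 mM | 20 mM |
| right-handed substrate | 28 mM | 44 mM | 20 mM | 20 mM | 20 mM | 20 mM | 20 mM |
| gas | 0.72 mM (held) | 0.72 mM (held) | 0.72 mM (held) | 0.72 mM (held) | 0.72 mM (held) | 0.72 mM (held) | 0.72 mM (held) |
| catalyst | 6.5 mol% | 6.5 mol% | 13 mol% | 6.5 mol% | 6.5 mol% | 6.5 mol% | 6.5 mol% |
| temperature | −40 °C | 10 °C | −40 °C | −35 °C | −5 °C | 25 °C | 55 °C |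
| remark | run made earlier | run made earlier | run made earlier |  |  |  |  |
| time |  |  |  | 12 d | 12 d | 12 d | 12 d |

- alpha (time / d: left-handed product / %, right-handed product / %): 0.625: 0.9, 0; 1.67: 1.9, 0.1; 3.00: 4.3, 0; 5.00: 7.3, 0.4; 8.00: 10.1, 0.7; 10.0: 12.5, 0.1
- eta (time / h: left-handed product / %, right-handed product / %): 4.00: 1.4, 0; 8.00: 2.0, 0; 12.0: 3.1, 0.3; 15.0: 4.1, 0.5; 20.0: 5.2, 0.8; 25.0: 6.7, 0
- theta (time / d: left-handed product / %, right-handed product / %): 0.833: 2.3, 0.3; 2.50: 4.8, 0; 4.00: 7.1, 0.3; 6.00: 10.4, 0.8; 10.0: 17.4, 0.8

(each reading ± 0.3 percentage points)

- catalyst is single-handed; left-handed substrate and right-handed substrate are mirror images of each other, charged as a racemate, each of them at the stated concentration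
- at the start none of partner is dissolved
- reactions considered so far: partner + catalyst + left-handed substrate -> catalyst + left-handed product; partner -> decomposed reagent; partner + catalyst + right-handed substrate -> catalyst + right-handed product; gas <-> partner
- an excess is the difference of the two amounts in percent of their sum
- an excess is below zero if the other one leads

* the flask that comes out highest in excess of left-handed product over right-handed product, or "all alike" when all lie within 1.5 percentage points (east / south-east / north / west / all alike)
* excess of left-handed product over right-handed product at the end, east
* excess of left-handed product over right-handed product at the end, south-east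
* excess of left-handed product over right-handed product at the end, north
* excess of left-handed product over right-handed product at the end, west

So we compare the two rates at one moment. Their ratio, left-handed product over right-handed product, is m = s · c(left-handed substrate)/c(right-handed substrate). Here s is the selectivity factor, read as left-handed over right-handed product summed over the later alpha and theta readings: 20.9 at −40 °C. At the start m equals s, and what is being made carries an excess of (m−1)/(m+1).

Catalyst, by hand, speeds both paths alike, so it leaves s and brings depletion sooner. Theta, with twice the loading on less substrate, made 6.96 mM of left-handed product in 10.0 d, and alpha made 7.00 mM in 10.0 d, which fits a rate proportional to catalyst times substrate.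

Time, by hand, leaves s and lowers m, since the left-handed substrate goes faster. Theta's last reading has used 34.8% of its left-handed substrate. Scaled to the loading and time of east, at the temperature of theta, that leaves 77.4% of it. With c(right-handed substrate) taken near its charge, m is then about 16.2 at the end, and we commit to east a little below 90.9%.

Temperature, by hand, lowers s and speeds the run. Eta reads s = 11.9 at 10 °C, lower than the cold value, and its average flow is 0.236 mM h⁻¹. Eta holds more substrate and catalyst than the four flasks, so we scale that flow by catalyst times substrate, which over 12 d gives 14.0 mM of the 40.0 mM charged. Scaled the same way, eta runs 3.25 times as fast as alpha, and one more such step for west gives 45.5 mM, more than that charge, so we reckon west may use up the left-handed substrate, and perhaps north. Then left-handed product stands at half the charge, m falls towards zero, and right-handed product catches up. We commit to a steep fall from east to west, with west near zero.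

The forecast stays higher on the warm side, with 90%, 85%, 79% and 71% from east to west: “Selectivity falls and the fast enantiomer depletes with warming, so product excess drops”.

The flasks give 89.6%, 66.6%, 13.2% and 0.119% in that order, with east the highest.

    partner + catalyst + left-handed substrate → catalyst + left-handed product (k = 1.20 × 10⁵ M⁻² h⁻¹, Ea = 42.0 kJ mol⁻¹)
    partner → decomposed reagent (k = 0.00250 h⁻¹, Ea = 101 kJ mol⁻¹)
    partner + catalyst + right-handed substrate → catalyst + right-handed product (k = 10000 M⁻² h⁻¹, Ea = 48.0 kJ mol⁻¹)
    gas ⇌ partner, rate k4*(csat - [partner]) (kL = 0.380 h⁻¹)
    (constants at 25 °C)

In east at 12.0 d, c(left-handed substrate) is 33.2% and c(right-handed substrate) is 49.1%, so m with the cold s is still 14.1. The neighbouring flask is east run at −10 °C, with amounts and time held. Its 4.26% against 43.1% gives m = 2.07 with the cold s and 1.18 with the s of eta. That neighbour holds 45.7% of left-handed product, and its excess stands at 73.8%.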